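**Retrosynthetic overview**
1. 8 ⇒ furfuryl alcohol 5 + NH3. Both ring C–N bonds are made last, in a one-flask O→N ring exchange in which the CH2OH carbon becomes the CHO group.
2. 5 ⇒ carboxylic acid 4 (carboxyl reduction).
3. 4 ⇒ 3-methylfuran-2-carboxylic acid 1 + 1-bromodocosane 2 (lateral alkylation; C1 + C22 gives the C23 chain, placed next to the future formyl carbon).
4. Ring order: furan (purchased) → 2H-pyran-3(6H)-one 6 (transient) → pyrrole (the only ring of the target, formed in the last step).

Assumption: the side chain is read as an unbranched C23 (n-tricosyl) chain, and the target (C28H51NO) has no stereocentre, so there is no enantiomer to control.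

**Step 1**
Reactants: 1 3-methylfuran-2-carboxylic acid; 2 1-bromodocosane
Product: 4 3-tricosylfuran-2-carboxylic acid, via dilithio dianion 3 (not isolated)
Conditions: LDA (commercial solution, 2.2 equiv), THF, −78 → 0 °C; then 2 (0.95 equiv) in THF/DMPU, 0 °C → rt; 1 M HCl work-up, recrystallisation
Reagents that add atoms: lithium diisopropylamide, [Li+].CC(C)[N-]C(C)C (supplies only the lithium of 3; no atom of it remains in 4)
Why: Lateral (vinylogous) deprotonation of the lithium furoate gives a carboxylate-stabilised extended enediolate, which undergoes SN2 alkylation by the primary bromide at the exocyclic carbon with recovery of furan aromaticity (carboxylic acid dianion alkylation); no stereocentre is formed.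

**Step 2**
Reactants: 4 3-tricosylfuran-2-carboxylic acid
Product: 5 (3-tricosylfuran-2-yl)methanol
Conditions: LiAlH4 (1.5 equiv), THF, 0 °C → reflux; H2O / 15% NaOH work-up (kept non-acidic)
Reagents that add atoms: none
Why: Standard LiAlH4 reduction of a carboxylic acid to the primary alcohol; the furan and the alkyl chain are inert to hydride, and no stereocentre is formed.

**Step 3**
Reactants: 5 (3-tricosylfuran-2-yl)methanol
Product: 8 3-tricosyl-1H-pyrrole-2-carbaldehyde, via Achmatowicz pyranone 6 (not isolated), via cyclic carbinolamine 7 (not isolated)
Conditions: mCPBA (1.0 equiv), CH2Cl2, 0 °C → rt; then solvent switch, NH4OAc (10 equiv), AcOH (2 equiv), THF–EtOH, 55 °C, N2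
Reagents that add atoms: ammonium acetate, CC(=O)[O-].[NH4+] (ring nitrogen of 7 and 8); mCPBA, O=C(OO)c1cccc(Cl)c1 (one oxygen, carried in 6 and 7 and lost again as water before 8)
Why: Proposed new method: this is a one-flask furan-to-pyrrole O→N exchange with the carbinol as internal reductant: the peracid (Achmatowicz oxidation) unmasks the furan as pyranone 6, the cyclic form of (Z)-HOCH2–CO–C(R)=CH–CHO; ammonia condenses with the C5 aldehyde and the C2 ketone to give 7 (both ring C–N bonds); loss of the C2 hydroxyl gives a cyclic ketiminium ion whose imine–enaminol (Heyns-type) tautomerisation towards CH2OH moves the oxidation level onto the exocyclic carbon, and vinylogous loss of the C5 hydroxyl then aromatises irreversibly to the 2-formylpyrrole (net 6 + NH3 → 8 + 2 H2O, redox-neutral); nitrogen is tied to C2 and C5 before the exocyclic carbon becomes an aldehyde, which disfavours the 3-hydroxypyridine channel; the closest known reaction types are the Paal–Knorr pyrrole synthesis and the Maillard-type condensation of primary amines with sugar-derived dihydropyranones to N-alkyl-2-formylpyrroles, neither shown with ammonia on an aldehyde-terminated Achmatowicz product to give an N–H, 5-unsubstituted 2-formylpyrrole; the transient stereocentres of 6 and 7 vanish and 8 has none.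

**Compound list**
1 | 3-methylfuran-2-carboxylic acid | Cc1ccoc1C(=O)O | starting material
2 | 1-bromodocosane | CCCCCCCCCCCCCCCCCCCCCCBr | starting material
3 | dilithium 3-(methanidyl)furan-2-carboxylate (lateral dianion of 1, not isolated) | [Li+].[Li+].[CH2-]c1ccoc1C(=O)[O-] | intermediate
4 | 3-tricosylfuran-2-carboxylic acid | CCCCCCCCCCCCCCCCCCCCCCCc1ccoc1C(=O)O | intermediate
5 | (3-tricosylfuran-2-yl)methanol | CCCCCCCCCCCCCCCCCCCCCCCc1ccoc1CO | intermediate
6 | 6-hydroxy-4-tricosyl-2H-pyran-3(6H)-one (racemic hemiacetal, not isolated) | CCCCCCCCCCCCCCCCCCCCCCCC1=CC(O)OCC1=O | intermediate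
7 | 2-(hydroxymethyl)-3-tricosyl-2,5-dihydro-1H-pyrrole-2,5-diol (stereoisomer mixture, not isolated) | CCCCCCCCCCCCCCCCCCCCCCCC1=CC(O)NC1(O)CO | intermediate
8 | 3-tricosyl-1H-pyrrole-2-carbaldehyde (achiral) | CCCCCCCCCCCCCCCCCCCCCCCc1cc[nH]c1C=O | target

**Total step count:** 3. **Longest linear sequence:** 3.

**Steps most likely to fail**

Step 3 (the proposed new step).
- The cyclic ketiminium ion may lose its C5–H instead of a carbinol C–H. That would end as a 5-(hydroxymethyl)pyrrolin-2-one.
- It may also expel formaldehyde, or the enedicarbonyl may oligomerise with ammonia.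
- The fallback uses known chemistry only. It sets out from 1-bromodocosane 2 and comes back at 8.
- Commercial 4-methylpyridine is deprotonated at the methyl group with LDA (THF, −78 °C) and alkylated with 2 to give 4-tricosylpyridine F1.
- mCPBA in CH2Cl2 converts it into 4-tricosylpyridine 1-oxide F2.
- UV irradiation at about 300 nm in aqueous tert-butanol containing a copper(II) salt then triggers the known photochemical valence isomerisation of pyridine N-oxides (oxaziridine, then 1,2-oxazepine, then 2-acylpyrrole).
- The two α-positions of the 4-substituted N-oxide are equivalent, so only the 3-substituted 2-formylpyrrole 8 can form.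

Step 1.
- Deprotonation may occur at furan C5 instead of the methyl group.
- The enediolate may be alkylated at the ring α-carbon.
- The waxy bromide may react sluggishly.
- The fallback reverses the polarity of the C–C bond. It sets out from 2 and comes back at 5.
- Compound 2 is converted with magnesium in THF into docosylmagnesium bromide F3.
- Commercial methyl 3-methylfuran-2-carboxylate is brominated with NBS/AIBN to methyl 3-(bromomethyl)furan-2-carboxylate F4.
- Li2CuCl4-catalysed coupling of the two at −40 °C gives methyl 3-tricosylfuran-2-carboxylate F5.
- LiAlH4 reduces this ester directly to 5.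

Step 2.
- The lithium/aluminium carboxylate of the long-chain acid may precipitate and reduce incompletely.
- The furfuryl alcohol is acid-sensitive during work-up.
- The fallback activates the acid first and uses a mild borohydride. It sets out from 4 and comes back at 5.
- Ethyl chloroformate and Et3N in THF at −10 °C give ethyl carbonic 3-tricosylfuran-2-carboxylic anhydride F6.
- This soluble neutral species is reduced with NaBH4 in THF–MeOH at 0 °C to 5.

**Further compounds**
F1 | step 3 | 4-tricosylpyridine | CCCCCCCCCCCCCCCCCCCCCCCc1ccncc1
F2 | step 3 | 4-tricosylpyridine 1-oxide | CCCCCCCCCCCCCCCCCCCCCCCc1cc[n+]([O-])cc1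
F3 | step 1 | docosylmagnesium bromide | CCCCCCCCCCCCCCCCCCCCCC[Mg]Br
F4 | step 1 | methyl 3-(bromomethyl)furan-2-carboxylate | COC(=O)c1occc1CBr
F5 | step 1 | methyl 3-tricosylfuran-2-carboxylate | CCCCCCCCCCCCCCCCCCCCCCCc1ccoc1C(=O)OC
F6 | step 2 | ethyl carbonic 3-tricosylfuran-2-carboxylic anhydride | CCCCCCCCCCCCCCCCCCCCCCCc1ccoc1C(=O)OC(=O)OCC
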